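**Plan**

1. Retrosynthetic cuts: the five MOM ethers come off last; before that, O1–C2 (ring C) and O7L–C3 (ring F) are cut together, which opens the cis-fused core to a 3-hydroxy-3,3-diaryl-1,2-dione; the dione goes back to an alkyne, the C2–C3 bond to an acetylide plus a diaryl ketone, and the C8L–CO bond to an aryl iodide, CO and an arylboronic acid.
2. Enabling feature: C2 is a carbinol carbon bearing ring B and C8L, and it is flanked by two ortho phenol oxygens, O1 of ring A (which must bond to C2) and O7L of the lower flavonol (which must bond to the neighbouring C3), so rings C and F are both latent in the open chain.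
3. Forward order: lower flavonol (pyranone ring by Algar–Flynn–Oyamada closure), aroyl group at C8L, acetylide of ring A added to that ketone, alkyne oxidised to the dione, three phenols freed, rings C and F closed in one operation, global deprotection.
4. Stereochemistry: C2 is set by enantioface selection at a planar ortho-quinone methide paired with a chiral phosphate; C3 is a hemiketal that settles cis under thermodynamic control.
5. Protecting groups: benzyl on the three phenols that are free in the cyclisation substrate (O1, O7L, O5L), methoxymethyl on the five that stay masked to the end.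

Key step: step 14

Remark: atom labels follow the upper flavanone unit (O1, C2, C3, C4, rings A, B, C); atoms of the lower flavonol carry the suffix L; ring F is the dihydrofuran O7L–C7L–C8L–C2–C3.
Remark: the phosphoric acid enantiomer is chosen to deliver the (2R,3S) series; the sense of induction cannot be predicted with confidence and is not assigned in advance.
Remark: O5L is left free in the cyclisation substrate, because it is para to C8L, chelated to the C4L carbonyl and unable to reach C2 or C3; this removes any need to differentiate O5L from O7L.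

**Route**

Step 1
Reactants: 1 2,4,6-trihydroxyacetophenone
Product: 2 1-[2,4-bis(benzyloxy)-6-hydroxyphenyl]ethan-1-one
Conditions: BnBr (2.1 equiv), K2CO3, DMF, 0 °C → rt
Reagents that add atoms: benzyl bromide, BrCc1ccccc1
Why: Williamson ether synthesis in which the para hydroxyl and one ortho hydroxyl are alkylated, while the last ortho hydroxyl is held in a hydrogen bond to the acetyl carbonyl and should stay free.

Step 2
Reactants: 2 1-[2,4-bis(benzyloxy)-6-hydroxyphenyl]ethan-1-one
Product: 3 1-[4,6-bis(benzyloxy)-2-hydroxy-3-iodophenyl]ethan-1-one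
Conditions: NIS (1.05 equiv), TFA (cat.), MeCN, 0 °C → rt
Reagents that add atoms: N-iodosuccinimide, O=C1CCC(=O)N1I
Why: Electrophilic aromatic iodination directed by the free phenol to its ortho carbon, which is less hindered than the position between the two benzyloxy groups and later becomes C8L.

Step 3
Reactants: 4 4-hydroxybenzaldehyde
Product: 5 4-(methoxymethoxy)benzaldehyde
Conditions: MOMCl, iPr2NEt, CH2Cl2, 0 °C → rt
Reagents that add atoms: chloromethyl methyl ether, COCCl
Why: O-alkylation of the phenol to its methoxymethyl acetal, which is stable to the basic and organometallic steps that follow.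

Step 4
Reactants: 3 1-[4,6-bis(benzyloxy)-2-hydroxy-3-iodophenyl]ethan-1-one; 5 4-(methoxymethoxy)benzaldehyde
Product: 6 (E)-1-[4,6-bis(benzyloxy)-2-hydroxy-3-iodophenyl]-3-[4-(methoxymethoxy)phenyl]prop-2-en-1-one
Conditions: KOH (aq), EtOH/THF, rt
Reagents that add atoms: none
Why: Claisen–Schmidt condensation of the methyl ketone enolate with the non-enolisable aldehyde, with dehydration of the aldol to the conjugated E-enone.

Step 5
Reactants: 6 (E)-1-[4,6-bis(benzyloxy)-2-hydroxy-3-iodophenyl]-3-[4-(methoxymethoxy)phenyl]prop-2-en-1-one
Product: 7 5,7-bis(benzyloxy)-3-hydroxy-8-iodo-2-[4-(methoxymethoxy)phenyl]-4H-chromen-4-one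
Conditions: 30% H2O2, NaOH (aq), MeOH/THF, 0 °C → rt
Reagents that add atoms: hydrogen peroxide, OO
Why: Algar–Flynn–Oyamada oxidation, in which the 2'-phenoxide closes on the beta carbon of the peroxide-activated enone and the dihydroflavonol is oxidised on to the flavonol; the electron-rich 4-alkoxyphenyl ring should favour this six-membered closure over aurone formation.

Step 6
Reactants: 7 5,7-bis(benzyloxy)-3-hydroxy-8-iodo-2-[4-(methoxymethoxy)phenyl]-4H-chromen-4-one
Product: 8 5,7-bis(benzyloxy)-8-iodo-3-(methoxymethoxy)-2-[4-(methoxymethoxy)phenyl]-4H-chromen-4-one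
Conditions: MOMCl, iPr2NEt, CH2Cl2, 0 °C → 40 °C
Reagents that add atoms: chloromethyl methyl ether, COCCl
Why: O-alkylation of the acidic enolic 3-hydroxyl of the flavonol to its MOM acetal, a standard protection of flavonols.

Step 7
Reactants: 8 5,7-bis(benzyloxy)-8-iodo-3-(methoxymethoxy)-2-[4-(methoxymethoxy)phenyl]-4H-chromen-4-one; 9 4-(methoxymethoxy)phenylboronic acid
Product: 10 5,7-bis(benzyloxy)-3-(methoxymethoxy)-8-[4-(methoxymethoxy)benzoyl]-2-[4-(methoxymethoxy)phenyl]-4H-chromen-4-one
Conditions: CO (4 atm), PdCl2(IPr)(3-chloropyridine) (3 mol%; IPr = 1,3-bis(2,6-diisopropylphenyl)imidazol-2-ylidene), Cs2CO3, chlorobenzene, 80 °C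
Reagents that add atoms: carbon monoxide, [C-]#[O+]
Why: Carbonylative Suzuki–Miyaura coupling, in which the aryl iodide adds to zerovalent palladium, CO insertion outruns direct transmetalation because both ortho positions are substituted, and the acylpalladium is arylated by the boronate; this carbene-ligated catalyst type is established for di-ortho-substituted aryl iodides.

Step 8
Reactants: 11 2,4,6-trihydroxybenzaldehyde
Product: 12 2-hydroxy-4,6-bis(methoxymethoxy)benzaldehyde
Conditions: MOMCl (2.2 equiv), iPr2NEt, CH2Cl2, 0 °C → rt
Reagents that add atoms: chloromethyl methyl ether, COCCl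
Why: Selective O-alkylation of the two more acidic hydroxyls, the remaining ortho hydroxyl being deactivated by its hydrogen bond to the formyl group.

Step 9
Reactants: 12 2-hydroxy-4,6-bis(methoxymethoxy)benzaldehyde
Product: 13 2-(benzyloxy)-4,6-bis(methoxymethoxy)benzaldehyde
Conditions: BnBr, K2CO3, DMF, 60 °C
Reagents that add atoms: benzyl bromide, BrCc1ccccc1
Why: Williamson ether synthesis on the chelated phenol under forcing but standard conditions, which marks the future O1 with a group that can be removed without acid.

Step 10
Reactants: 13 2-(benzyloxy)-4,6-bis(methoxymethoxy)benzaldehyde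
Product: 14 1-(benzyloxy)-2-ethynyl-3,5-bis(methoxymethoxy)benzene
Conditions: dimethyl (1-diazo-2-oxopropyl)phosphonate, K2CO3, MeOH/THF, rt
Reagents that add atoms: dimethyl (1-diazo-2-oxopropyl)phosphonate, CC(=O)C(=[N+]=[N-])P(=O)(OC)OC
Why: Seyferth–Gilbert homologation in its Ohira–Bestmann form, which turns the aldehyde into the terminal alkyne under mild base that leaves benzyl and MOM ethers untouched.

Step 11
Reactants: 14 1-(benzyloxy)-2-ethynyl-3,5-bis(methoxymethoxy)benzene; 10 5,7-bis(benzyloxy)-3-(methoxymethoxy)-8-[4-(methoxymethoxy)benzoyl]-2-[4-(methoxymethoxy)phenyl]-4H-chromen-4-one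
Product: 16 racemic 8-{3-[2-(benzyloxy)-4,6-bis(methoxymethoxy)phenyl]-1-hydroxy-1-[4-(methoxymethoxy)phenyl]prop-2-yn-1-yl}-5,7-bis(benzyloxy)-3-(methoxymethoxy)-2-[4-(methoxymethoxy)phenyl]-4H-chromen-4-one, via lithium acetylide 15 (not isolated)
Conditions: nBuLi (1.0 equiv to 14), THF, −78 °C; then 10, LaCl3·2LiCl, −78 → −20 °C; aq NH4Cl
Reagents that add atoms: none
Why: 1,2-addition of a lithium acetylide to a diaryl ketone, for which the slim nucleophile tolerates the two ortho substituents, while the chromone carbonyl is a doubly donor-stabilised vinylogous ester with a fully substituted C2L and should not compete; the new carbinol centre is racemic and is erased in step 14.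

Step 12
Reactants: 16 racemic propargylic carbinol
Product: 17 racemic 1-[2-(benzyloxy)-4,6-bis(methoxymethoxy)phenyl]-3-{5,7-bis(benzyloxy)-3-(methoxymethoxy)-2-[4-(methoxymethoxy)phenyl]-4-oxo-4H-chromen-8-yl}-3-hydroxy-3-[4-(methoxymethoxy)phenyl]propane-1,2-dione
Conditions: KMnO4, NaHCO3, MgSO4, acetone/H2O, 0 °C → rt
Reagents that add atoms: potassium permanganate, [K+].[O-][Mn](=O)(=O)=O
Why: Permanganate oxidation of an internal alkyne to the 1,2-dione under buffered neutral conditions, which avoids acid at the ionisable carbinol and should spare aryl ethers that a stronger oxidant would degrade.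

Step 13
Reactants: 17 racemic protected hydroxy-dione
Product: 18 racemic 3-{5,7-dihydroxy-3-(methoxymethoxy)-2-[4-(methoxymethoxy)phenyl]-4-oxo-4H-chromen-8-yl}-3-hydroxy-1-[2-hydroxy-4,6-bis(methoxymethoxy)phenyl]-3-[4-(methoxymethoxy)phenyl]propane-1,2-dione
Conditions: H2 (1 atm), 10% Pd/C, NaHCO3 (solid), EtOAc, rt; filtered and used at once
Reagents that add atoms: none
Why: Hydrogenolysis of the three aryl benzyl ethers, which should be faster than reduction of the hindered dione, with solid bicarbonate keeping the medium free of acid so that the carbinol is not ionised before the chiral catalyst is present.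

Step 14
Reactants: 18 racemic open-chain hydroxy-dione with O1–H, O7L–H and O5L–H free
Product: 21 (2R,3S)-cis-fused cyclisation product carrying five MOM ethers (O5 and O7 of ring A; O4' of ring B; O3L; O4'L) with O5L–H and C3–OH free, via ortho-quinone methide 19 (not isolated), via ring C-closed phenol-dione 20 (not isolated)
Conditions: TRIP [3,3'-bis(2,4,6-triisopropylphenyl)-1,1'-binaphthyl-2,2'-diyl hydrogen phosphate] (10 mol%; the enantiomer that gives the drawn configuration), 4 Å MS, toluene, 0 °C → rt
Reagents that add atoms: none
Why: Proposed new method: the phosphoric acid protonates the tertiary C2 hydroxyl while its phosphoryl oxygen accepts O7L–H, so water is lost and the planar ortho-quinone methide 19 (C8L=C2, O7L as carbonyl) forms as a hydrogen-bonded pair with the chiral phosphate, the hemiketal tautomers of 18 feeding the same intermediate; the closest known reaction type is the chiral phosphoric acid-catalysed enantioselective addition of nucleophiles to ortho-quinone methides generated in situ from ortho-hydroxybenzhydryl alcohols, extended here to an intramolecular oxygen nucleophile at a fully substituted, acyl-bearing methide carbon. Ring C closes by 6-exo-trig attack of the ring A phenol O1 on the methide carbon C2, which rearomatises the lower ring and gives 20 with O7L–H restored. Ring F closes by 5-exo-trig addition of O7L–H to the adjacent C3 carbonyl of the dione, the C4 carbonyl being a deactivated aryl ketone whose capture would give a strained bridged ketal. C2 is controlled by the catalyst, whose phosphate bridges the quinone methide oxygen and O1–H inside the pocket of the 2,4,6-triisopropylphenyl groups and so exposes one face of the planar methide, whereas C3 is an equilibrating hemiketal that can close only cis in the 6/5-fused system and therefore follows C2. The step needs enantioface selectivity at C2 and site selectivity among three free phenols: O1 alone reaches C2 through a six-membered ring, O7L alone reaches C3 through a five-membered ring, O5L is para to C8L and tied to the C4L carbonyl, and ring B is kept as its MOM ether so that no uncatalysed para-quinone methide pathway opens through it. The sieves take up the water, and closure of ring F removes the free O7L–H that a return to the methide would need, which should protect the product from racemisation.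

Step 15
Reactants: 21 (2R,3S)-pentakis(methoxymethyl)-protected cyclisation product
Product: 22 CNP0314633.1, the (2R,3S)-configured target
Conditions: 1 M HCl (aq), THF, rt → 35 °C
Reagents that add atoms: none
Why: Acid hydrolysis of the five aryl MOM acetals; methanol is left out so that the C3 hemiketal is not converted into a methyl ketal, and the temperature is kept low to disfavour reopening of the core.

**Compound list**

1 | 2,4,6-trihydroxyacetophenone | CC(=O)c1c(O)cc(O)cc1O | starting material
2 | 1-[2,4-bis(benzyloxy)-6-hydroxyphenyl]ethan-1-one | CC(=O)c1c(O)cc(OCc2ccccc2)cc1OCc1ccccc1 | intermediate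
3 | 1-[4,6-bis(benzyloxy)-2-hydroxy-3-iodophenyl]ethan-1-one | CC(=O)c1c(O)c(I)c(OCc2ccccc2)cc1OCc1ccccc1 | intermediate
4 | 4-hydroxybenzaldehyde | O=Cc1ccc(O)cc1 | starting material
5 | 4-(methoxymethoxy)benzaldehyde | O=Cc1ccc(OCOC)cc1 | intermediate
6 | (E)-1-[4,6-bis(benzyloxy)-2-hydroxy-3-iodophenyl]-3-[4-(methoxymethoxy)phenyl]prop-2-en-1-one | O=C(/C=C/c1ccc(OCOC)cc1)c1c(O)c(I)c(OCc2ccccc2)cc1OCc1ccccc1 | intermediate
7 | 5,7-bis(benzyloxy)-3-hydroxy-8-iodo-2-[4-(methoxymethoxy)phenyl]-4H-chromen-4-one | O=c1c(O)c(-c2ccc(OCOC)cc2)oc2c(I)c(OCc3ccccc3)cc(OCc3ccccc3)c12 | intermediate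
8 | 5,7-bis(benzyloxy)-8-iodo-3-(methoxymethoxy)-2-[4-(methoxymethoxy)phenyl]-4H-chromen-4-one | O=c1c(OCOC)c(-c2ccc(OCOC)cc2)oc2c(I)c(OCc3ccccc3)cc(OCc3ccccc3)c12 | intermediate
9 | 4-(methoxymethoxy)phenylboronic acid | OB(O)c1ccc(OCOC)cc1 | starting material
10 | 5,7-bis(benzyloxy)-3-(methoxymethoxy)-8-[4-(methoxymethoxy)benzoyl]-2-[4-(methoxymethoxy)phenyl]-4H-chromen-4-one | O=C(c1ccc(OCOC)cc1)c1c(OCc2ccccc2)cc(OCc2ccccc2)c2c(=O)c(OCOC)c(-c3ccc(OCOC)cc3)oc12 | intermediate
11 | 2,4,6-trihydroxybenzaldehyde | O=Cc1c(O)cc(O)cc1O | starting material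
12 | 2-hydroxy-4,6-bis(methoxymethoxy)benzaldehyde | O=Cc1c(O)cc(OCOC)cc1OCOC | intermediate
13 | 2-(benzyloxy)-4,6-bis(methoxymethoxy)benzaldehyde | O=Cc1c(OCc2ccccc2)cc(OCOC)cc1OCOC | intermediate
14 | 1-(benzyloxy)-2-ethynyl-3,5-bis(methoxymethoxy)benzene | C#Cc1c(OCc2ccccc2)cc(OCOC)cc1OCOC | intermediate
15 | lithium acetylide of 14 (not isolated) | [Li]C#Cc1c(OCc2ccccc2)cc(OCOC)cc1OCOC | intermediate
16 | racemic tertiary propargylic carbinol joining ring A alkyne, ring B and C8L of the lower flavonol | OC(C#Cc1c(OCc2ccccc2)cc(OCOC)cc1OCOC)(c1ccc(OCOC)cc1)c1c(OCc2ccccc2)cc(OCc2ccccc2)c2c(=O)c(OCOC)c(-c3ccc(OCOC)cc3)oc12 | intermediate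
17 | racemic 3-hydroxy-3,3-diaryl-1,2-dione with three benzyl and five MOM ethers | O=C(C(=O)C(O)(c1ccc(OCOC)cc1)c1c(OCc2ccccc2)cc(OCc2ccccc2)c2c(=O)c(OCOC)c(-c3ccc(OCOC)cc3)oc12)c1c(OCc2ccccc2)cc(OCOC)cc1OCOC | intermediate
18 | racemic open-chain 3-hydroxy-3,3-diaryl-1,2-dione with O1–H, O7L–H and O5L–H free and five MOM ethers (drawn open; ring-chain hemiketal tautomers are expected in equilibrium) | O=C(C(=O)C(O)(c1ccc(OCOC)cc1)c1c(O)cc(O)c2c(=O)c(OCOC)c(-c3ccc(OCOC)cc3)oc12)c1c(O)cc(OCOC)cc1OCOC | intermediate
19 | ortho-quinone methide (C8L=C2 exocyclic, O7L as carbonyl), not isolated | O=C(c1c(O)cc(OCOC)cc1OCOC)C(=O)C(c1ccc(OCOC)cc1)=C1C(=O)C=C(O)C2=C1OC(c1ccc(OCOC)cc1)=C(OCOC)C2=O | intermediate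
20 | (2R)-ring C-closed chromane-3,4-dione with O7L–H free, not isolated | O=C1c2c(OCOC)cc(OCOC)cc2O[C@](c2ccc(OCOC)cc2)(c2c(O)cc(O)c3c(=O)c(OCOC)c(-c4ccc(OCOC)cc4)oc23)C1=O | intermediate
21 | (2R,3S)-cis-fused cyclisation product, pentakis(methoxymethyl) ether of the target with O5L–H and the C3 hemiketal OH free | O=C1c2c(OCOC)cc(OCOC)cc2O[C@]2(c3ccc(OCOC)cc3)c3c(cc(O)c4c(=O)c(OCOC)c(-c5ccc(OCOC)cc5)oc34)O[C@]12O | intermediate
22 | CNP0314633.1, (2R,3S); upper 3,5,7-trihydroxy-2-(4-hydroxyphenyl)chroman-4-one unit joined C2–C8L and C3–O7L to kaempferol, cis-fused | O=C1c2c(O)cc(O)cc2O[C@]2(c3ccc(O)cc3)c3c(cc(O)c4c(=O)c(O)c(-c5ccc(O)cc5)oc34)O[C@]12O | target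

**Step count and risks**

Total: 15 steps. Longest linear sequence: 11 steps (1, 2, 4, 5, 6, 7, 11, 12, 13, 14, 15).

Step 14 (key step). What may go wrong: the acid may fail to ionise a carbinol that sits next to the dione, or the cyclisation may run through a loosely bound ion pair or an uncatalysed background path, giving poor enantioface selectivity at C2. A more acidic N-triflyl phosphoramide of the appropriate hand, on the same binaphthyl backbone, would be tried first. Fallback with known chemistry: setting out from 18, an achiral Brønsted acid (diphenyl phosphate, catalytic, CH2Cl2, rt) would close both rings through the same quinone methide with no attempt at enantiocontrol. Because the fusion can only be cis, this should give the racemate, that is 21 together with the enantiomer of 21 F1. Preparative HPLC on an amylose tris(3,5-dimethylphenylcarbamate) phase would separate the two, and the route is rejoined at 21.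

Step 12. What may go wrong: over-oxidation with cleavage next to the tertiary carbinol, or competing attack of permanganate on the electron-rich rings or the pyranone double bond. Fallback: setting out from 16, semi-hydrogenation (H2, Pd/CaCO3 poisoned with Pb(OAc)2, quinoline, EtOAc) would give the (Z)-alkene F2, which leaves the benzyl ethers in place. Dihydroxylation with catalytic OsO4 and NMO would give the triol F3 as a diastereomer mixture of no consequence. IBX in DMSO would then oxidise both secondary carbinols without cleaving the diol, and the route is rejoined at 17.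

Step 15. What may go wrong: acid-promoted reopening of ring F together with ionisation of the C2–O1 bond would pass through the planar quinone methide and erode the enantiomeric purity; cleavage may also stop short of all five ethers. Fallback: setting out from 21, TMSOTf with 2,2'-bipyridyl in MeCN at 0 °C would exchange the aryl MOM ethers for silyl ethers under buffered aprotic conditions and silylate the two free hydroxyls, giving the heptakis(trimethylsilyl) derivative F4. Hydrolysis of the silyl ethers in wet THF with a trace of acetic acid at 0 °C would then release the phenols without strong protic acid, and the route is rejoined at 22.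

**Further compounds**

F1 | step 14 | enantiomer of 21, (2S,3R) | O=C1c2c(OCOC)cc(OCOC)cc2O[C@@]2(c3ccc(OCOC)cc3)c3c(cc(O)c4c(=O)c(OCOC)c(-c5ccc(OCOC)cc5)oc34)O[C@@]12O
F2 | step 12 | racemic (Z)-alkene from semi-hydrogenation of 16 | OC(/C=C\c1c(OCc2ccccc2)cc(OCOC)cc1OCOC)(c1ccc(OCOC)cc1)c1c(OCc2ccccc2)cc(OCc2ccccc2)c2c(=O)c(OCOC)c(-c3ccc(OCOC)cc3)oc12
F3 | step 12 | 1,2,3-triol from dihydroxylation of F2 (diastereomer mixture, configuration not defined) | OC(C(O)C(O)(c1ccc(OCOC)cc1)c1c(OCc2ccccc2)cc(OCc2ccccc2)c2c(=O)c(OCOC)c(-c3ccc(OCOC)cc3)oc12)c1c(OCc2ccccc2)cc(OCOC)cc1OCOC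
F4 | step 15 | (2R,3R)-heptakis(trimethylsilyl) derivative of the target | O=C1c2c(O[Si](C)(C)C)cc(O[Si](C)(C)C)cc2O[C@]2(c3ccc(O[Si](C)(C)C)cc3)c3c(cc(O[Si](C)(C)C)c4c(=O)c(O[Si](C)(C)C)c(-c5ccc(O[Si](C)(C)C)cc5)oc34)O[C@]12O[Si](C)(C)C
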